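I decided to keep elm at 72 mM of catalyst and stop it at 1.0 h, after first asking what end state the flask must reach and how far it would still be from that state when stopped.

in all of them: substrate 2.9 M
- spring: catalyst 47 mM; run made earlier
- autumn: catalyst 190 mM; run made earlier
- elm: catalyst 72 mM; time 1.0 h
- alder: catalyst 140 mM; time 1.0 h
- birch: catalyst 290 mM; time 1.0 h

| run | time / min | isomer of the product A / % | other conformer / % | substrate / % | target / % | isomer of the product B / % |
|---|---|---|---|---|---|---|
| spring | 5.00 | 3.6 | 52.0 | 24.7 | 12.8 | 5.5 |
| spring | 8.00 | 9.3 | 50.2 | 19.3 | 16.9 | 4.8 |
| spring | 12.0 | 10.5 | 43.0 | 17.0 | 21.0 | 7.0 |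
| spring | 20.0 | 15.9 | 31.8 | 14.5 | 26.6 | 9.7 |
| spring | 40.0 | 26.5 | 16.4 | 5.9 | 36.9 | 14.1 |
| spring | 60.0 | 31.0 | 7.9 | 1.1 | 42.0 | 16.7 |
| autumn | 4.00 | 8.3 | 33.2 | 12.0 | 33.5 | 12.5 |
| autumn | 12.0 | 22.6 | 10.0 | 1.9 | 44.5 | 15.8 |
| autumn | 20.0 | 26.9 | 3.1 | 0 | 47.3 | 17.3 |
| autumn | 30.0 | 30.6 | 1.6 | 0 | 51.2 | 18.4 |
| autumn | 50.0 | 30.7 | 1.6 | 0 | 50.7 | 17.2 |
| autumn | 60.0 | 32.6 | 1.0 | 1.0 | 51.0 | 20.1 |

(scatter of a reading: 1 percentage point)

- what was read earlier has a scatter of 1 percentage point, one standard deviation

* which of these there is most of at the end, counted by the substrate in it, elm (isomer of the product A / target / other conformer / isomer of the product B)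
* which of these there is most of at the end, counted by the substrate in it, alder (isomer of the product A / target / other conformer / isomer of the product B)
* which of these there is most of at the end, counted by the substrate in it, birch (isomer of the product A / target / other conformer / isomer of the product B)
* amount of the one of these that there is most of at the end, in percent of the substrate charged, elm
* amount of the one of these that there is most of at the end, in percent of the substrate charged, alder
* amount of the one of these that there is most of at the end, in percent of the substrate charged, birch

I added substrate and other conformer into one pool, the fraction of the charge not yet product. In the spring run this pool fell from 60.0% at 12.0 min to 9.00% at 60.0 min, which gave 0.0395 min⁻¹. I carried this as the pool constant, the pseudo-first-order fall of the logarithm of the pool per unit time, taken as proportional to catalyst. Scaled to the autumn charge it gave 0.160 min⁻¹, and the autumn readings gave 0.167 min⁻¹ by themselves, so the second run supported the scaling.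

The pool left at 1.0 h then came to 2.64% in elm, 0.0856% in alder and <0.001% in birch. For the end state, the autumn run read target at 51.0% and isomer of the product A at 32.6% at 60.0 min. Late in the spring run, target took 0.413 of the pool lost, which pointed to an end near 45.7% for that run, less than the autumn reading of target. With that share, the pool still unconverted in elm stood for about 1.1 percentage points of target, less than the 5.3 points between those two ends, so I left the time alone and treated more catalyst as a way of moving the end state.

The forecast named target for every flask, with 46% for elm (43.5% to 48.5%), 49.5% for alder (47% to 52%) and 52% for birch (49.5% to 55%), on the ground that “More catalyst captures more substrate before equilibration”. It put the unconverted part of elm at 3 to 4 per cent, where my reckoning gave 2.64%.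

The flasks gave target at 45.3% in elm, target at 48.9% in alder and target at 52.7% in birch.

Elm had not quite come to rest: its pool stood at 3.49% at 1.0 h, against my 2.64%, and at 10.0 h its target reached 46.8%. Alder held a pool of 0.185%, and its target went from 48.9% to 48.9% over the same longer time. Birch held 0% of substrate and 0% of other conformer, and the longer run left its target unchanged. At 10.0 h birch stood at 52.7% against 46.8% in elm.

    substrate ⇌ other conformer (K = 2.40, k = 0.00700 s⁻¹)
    substrate + catalyst → catalyst + target (k = 0.0270 M⁻¹ s⁻¹)
    catalyst + other conformer → catalyst + isomer of the product A (k = 0.00730 M⁻¹ s⁻¹)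
    target ⇌ isomer of the product B (K = 0.380, k = 0.0150 s⁻¹)

For the neighbour flask, alder with 0.35 M of catalyst, the pool constant gave <0.001% of pool left at 1.0 h. The computed flask held 0% of substrate, 0% of other conformer and 53.8% of target.

All runs were generated by integration on assumed constants; scatter was added.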